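## Analysis of the target

Target 23 is a longipinane-type sesquiterpenoid, a tricyclo[5.4.0.0^2,8]undecan-11-one with two angelate [(Z)-2-methylbut-2-enoate] esters. Atoms are labelled with the letter C (compounds carry plain numerals): C1 (CH–O next to the gem-dimethyl carbon), C2 (CH2), C3 (CH–O), C4 (quaternary, methyl), C5, C6, C7 (cyclobutane CH), C8 (C=O), C9 (CH2), C10 (CH–CH3), C11 (CMe2).

The cyclobutane C4–C5–C6–C7 is shared by all three rings. C8–C9–C10 bridges C7 and C5 on one face, giving a bicyclo[3.1.1]heptan-2-one. C3–C2–C1–C11 bridges C4 and C6 on the other face, giving the seven-membered ring.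

There are seven stereocentres (1R,3R,4R,5S,6S,7R,10R in these labels). C4–C7 are locked together by the ring topology, the C10 methyl lies on the side of C6, and the C1 and C3 oxygens are trans.

The two faces of the seven-membered ring differ only through the remote C8 carbonyl and C10 methyl. Substrate control at C3 is therefore unreliable and C3 should be set by a reagent.

Sensitive groups are the angelates (Z to E isomerisation by base, nucleophilic catalysts, radicals), the strained cyclobutane (cationic rearrangement) and every β-oxygenated ketone on the way (retro-aldol, elimination).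

The synthesis is hard because every [2+2] retron of the cyclobutane opens the six- and seven-membered rings together, and two quaternary carbons (C4, C11) flank the four-membered ring.

The feature that invites the chosen move is C6. Besides its ring bonds it carries only H and C11, while C4 carries methyl and chain as an E-trisubstituted alkene would deliver them. A bicyclo[3.1.1]heptan-6-one with C6 as the carbonyl is exactly the product of an intramolecular ketene–alkene [2+2], and that carbonyl is the handle for the C6–C11 bond.

## Retrosynthetic reasoning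

**Esters.** The two C–O acyl bonds of 23 are cut last, giving diol 20 and two molecules of angelic acid 21. The angelates tolerate little, so nothing may follow their introduction.

**C1 carbinol.** Diol 20 is traced to hydroxy diketone 19 by cutting the C1–H bond. A hydroxyl-directed hydride delivery from the C3 hydroxyl sets C1 trans to C3 and leaves the isolated C8 ketone alone. 19 comes from silyl ether 18.

**C8 ketone.** 18 comes from alcohol 17 and benzoate 16. The C8 oxygen must stay at the alcohol level as long as C6 bears oxygen, because a C8 ketone β to a C6 alkoxide would fragment the cyclobutane by retro-aldol cleavage of C6–C7.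

**C6–H.** 16 is traced to oxalate 15 and tertiary alcohol 14 (C6–O replaced by C6–H through a radical). The ring fixes the configuration at C6, so this costs no stereocontrol.

**Seven-membered ring, C6–C11.** 14 is opened to enone 12. Conjugate hydride addition gives enolate 13 regiospecifically at C11, which adds to the cyclobutanone carbonyl. This bond is chosen because it joins the quaternary C11 to the cyclobutane with natural aldol polarity. Delivery from the C4 side chain is the only way to reach the face of C6 anti to the three-carbon bridge.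

**C2–C3.** 12 is traced through alcohol 11 to keto aldehyde 9 and 3-methylbut-3-en-2-one 10 by an aldol cut. C3 is set in an open chain by a chiral catalyst, which sidesteps the near-symmetric ring faces. Ketone 10 has one enolisable site and brings C2, C1, C11 and one of the two C11 methyl groups; the second appears in step 8.

**C3 aldehyde.** 9 comes from vinyl cyclobutanone 8 by cleavage of the vinyl group. The vinyl group is wanted in 8 for a second reason, given next.

**Key cut, C6–C7 and C4–C5.** 8 is opened through ketene 7 and acid chloride 6 to the acyclic diene acid 5. One thermal operation forms the cyclobutane and the six-membered ring and sets C4, C5 and C7. The 1,3-diene makes the alkene a good ketene partner and directs the ketene carbonyl carbon to C7. The precursor is an open chain with two stereocentres.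

**Chain.** 5 comes from enal 4 by methylenation. 4 comes from aldehyde 2 through α-benzoyloxy aldehyde 3 (asymmetric α-oxygenation, then E-selective olefination). 2 comes from (R)-citronellic acid 1 by ozonolysis. Acid carbons 1–6 of 2 become C6, C5, C10, C9, C8, C7, and the stereocentre of 1 becomes C10.

## Alternatives that were turned down

**Alternative 1:** (the textbook cyclobutane disconnection) Cut C4–C5 and C6–C7 as a photochemical enone–alkene [2+2]. Because the cyclobutane is common to the other two rings, the precursor is necessarily the eleven-membered dienone A1, and the forward key step is its transannular photocycloaddition.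
- Regiochemistry: the alkenes of A1 are linked by a three-atom and a four-atom tether. First bond formation to a five-membered ring (C7–C5) leads to the fused 5-4-6 skeleton, whereas the target needs the crossed mode on both tethers.
- Stereochemistry: the triplet enone loses the C7=C4 geometry, so C4 is not controlled, and nothing in A1 fixes the absolute sense of the cyclobutane.
- Step economy: a medium ring with three stereocentres and two E-alkenes costs more steps than the photoreaction saves.

**Alternative 2:** Cut C6–C7 alone as an intramolecular enolate alkylation. The C7 enolate of the cis-fused bicyclo[5.4.0]undecanone A2 would displace a C6 sulfonate (4-exo-tet).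
- The key step makes one bond and one ring, yet needs the whole 6–7 carbocycle with six stereocentres, including the quaternary C4 and a leaving group held anti to the enolate.
- C6 is flanked by the quaternary C11, so the SN2 step is neopentyl-like and slow; elimination toward C5 or fragmentation would compete.
- Kinetic deprotonation of the C8 ketone favours C9 over the hindered C7.

**Alternative 3:** Delete C9. The cyclohexanone is contracted in the retrosynthetic sense to the 9-nor ketone A3, a bicyclo[2.1.1]hexan-2-one of the kind a crossed [2+2] photocycloaddition of a 1,5-dien-3-one gives. The forward key step is a one-carbon ring expansion of A3 with a diazoalkane.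
- The insertion must choose migration of the secondary C10 over the bridgehead C7 in a strained unsymmetrical ketone, and nothing in A3 directs that choice.
- The bicyclo[2.1.1]hexyl system risks cyclobutane cleavage under the Lewis-acidic conditions.
- The photochemical step again scrambles C4 unless the seven-membered ring is closed first, which means a ten-membered ring precursor.

Key step: step 4

Assumption: the senses of induction in steps 2 and 6 are taken from the usual models (the S-configured shielding aminocatalyst gives the 5S benzoate, the (S,S)-ligand gives the R carbinol); if either is opposite, the enantiomeric catalyst is used and nothing else changes.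

## Route

Step 1
Reactants: 1 (3R)-3,7-dimethyloct-6-enoic acid [(R)-citronellic acid]
Product: 2 (3R)-3-methyl-6-oxohexanoic acid
Conditions: O3, CH2Cl2, −78 °C; then PPh3, −78 °C → rt
Reagents that add atoms: ozone, O=[O+][O-]
Why: Ozonolysis with reductive work-up cleaves the only alkene and leaves the stereocentre (future C10) untouched; the six-carbon acid chain maps onto C6, C5, C10, C9, C8, C7.

Step 2
Reactants: 2 (3R)-3-methyl-6-oxohexanoic acid
Product: 4 (3R,5S,6E)-5-(benzoyloxy)-3,7-dimethyl-8-oxooct-6-enoic acid, via α-benzoyloxy aldehyde 3 (not isolated)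
Conditions: (S)-2-[diphenyl(trimethylsilyloxy)methyl]pyrrolidine (10 mol %), (PhCO2)2, THF, 0 °C; then Ph3P=C(CH3)CHO (2.5 equiv), CH2Cl2, rt
Reagents that add atoms: dibenzoyl peroxide, O=C(OOC(=O)c1ccccc1)c1ccccc1; 2-(triphenylphosphoranylidene)propanal, CC(C=O)=P(c1ccccc1)(c1ccccc1)c1ccccc1
Why: Enamine-catalysed α-benzoyloxylation, in which the catalyst shields one enamine face and should set 5S (future C8), followed by Wittig olefination with a formyl-stabilised ylide, which should give the E-enal. The oxygen enters already acylated, so no free δ-hydroxy acid that would lactonise is ever formed; the excess ylide buffers the two acids.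

Step 3
Reactants: 4 (3R,5S,6E)-5-(benzoyloxy)-3,7-dimethyl-8-oxooct-6-enoic acid
Product: 5 (3R,5S,6E)-5-(benzoyloxy)-3,7-dimethylnona-6,8-dienoic acid
Conditions: Ph3PCH3Br, KN(SiMe3)2 (3 equiv each), THF, −78 → 0 °C; aq. citric acid
Reagents that add atoms: methyltriphenylphosphonium bromide, C[P+](c1ccccc1)(c1ccccc1)c1ccccc1.[Br-]
Why: Wittig methylenation of the aldehyde (the first equivalent of ylide only deprotonates the acid); at low temperature the benzoate should survive. The new vinyl group turns the alkene into a 1,3-diene and is the masked C3 aldehyde.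

Step 4
Reactants: 5 (3R,5S,6E)-5-(benzoyloxy)-3,7-dimethylnona-6,8-dienoic acid
Product: 8 (1R,2S,4R,5R,7R)-7-ethenyl-4,7-dimethyl-6-oxobicyclo[3.1.1]heptan-2-yl benzoate, via acid chloride 6 (not isolated), via ketene 7 (not isolated)
Conditions: Me2C=C(Cl)NMe2, CH2Cl2, 0 °C → rt; then slow addition to Et3N, toluene, 110 °C (high dilution)
Reagents that add atoms: none
Why: Dehydrochlorination of 6 gives the aldoketene 7, whose electrophilic central carbon (future C6) bonds to the diene terminus C7 while its α-carbon (C5) bonds to the methyl-bearing carbon C4 in a concerted, asynchronous thermal [π2s+π2a] cycloaddition. The closest known reaction type is the intramolecular ketene–alkene [2+2] of 5-alkenyl ketenes with a distally more substituted alkene, which gives bicyclo[3.1.1]heptan-6-ones; 1,3-dienes are the most reactive partners for ketenes. Two rings close: the six-membered ring C6–C5–C10–C9–C8–C7 by bonding of the ketene carbonyl carbon to the proximal alkene carbon, and the cyclobutanone by bonding of C5 to the distal carbon C4, i.e. the bridged (crossed) mode, which is secured because the developing positive charge at C4 is tertiary and allylic, whereas the fused bicyclo[3.2.0] mode would place it at the secondary C7. C4 is set by suprafacial transfer of the 6E geometry: the methyl group, cis to C8 on the alkene, ends up syn to the three-carbon bridge and the vinyl group on the face of the C6 carbonyl. C5 and C7 follow from the ring, and the alkene face that is attacked is chosen by the two centres already present: with the tether on the attacked face, allylic 1,3-strain against the C4 methyl places the C8 benzoate in the alkene plane pointing away and only C8–H on the far face, and the same face lets the C10 methyl lie pseudo-equatorial, away from the C4 methyl (matched 3R,5S pair). The step needs cyclisation to outrun ketene dimerisation, which slow addition at high dilution and the three-atom tether should provide, and reaction at the internal alkene only, which is secured because addition to the vinyl group would force the E-alkene into a seven- or eight-membered ring.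

Step 5
Reactants: 8 (1R,2S,4R,5R,7R)-7-ethenyl-4,7-dimethyl-6-oxobicyclo[3.1.1]heptan-2-yl benzoate
Product: 9 (1R,2S,4R,5R,7R)-7-formyl-4,7-dimethyl-6-oxobicyclo[3.1.1]heptan-2-yl benzoate
Conditions: O3, CH2Cl2, −78 °C; then PPh3
Reagents that add atoms: ozone, O=[O+][O-]
Why: Ozonolysis of the only alkene unmasks the C3 aldehyde; both carbonyl groups of 9 are non-enolisable (quaternary C4, bridgeheads C5 and C7), so the keto aldehyde should be stable.

Step 6
Reactants: 9 (1R,2S,4R,5R,7R)-7-formyl-4,7-dimethyl-6-oxobicyclo[3.1.1]heptan-2-yl benzoate; 10 3-methylbut-3-en-2-one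
Product: 11 (1R,2S,4R,5R,7R)-7-[(1R)-1-hydroxy-4-methyl-3-oxopent-4-en-1-yl]-4,7-dimethyl-6-oxobicyclo[3.1.1]heptan-2-yl benzoate
Conditions: 2,6-bis{[(2S)-2-(hydroxydiphenylmethyl)pyrrolidin-1-yl]methyl}-4-methylphenol [(S,S)-ProPhenol ligand, 10 mol %], Et2Zn (20 mol %), 4 Å molecular sieves, 10 (excess), THF, 0 °C
Reagents that add atoms: none
Why: Direct catalytic asymmetric aldol addition with the catalyst formed from Et2Zn and the ProPhenol ligand, a reaction type known for methyl vinyl ketones as donors and α-branched aldehydes as acceptors; 10 has a single enolisable position and the aldehyde reacts in preference to the ketone. The two faces of the formyl group differ only through remote groups, so the catalyst, not the substrate, should decide the C3 configuration (R).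

Step 7
Reactants: 11 (1R,2S,4R,5R,7R)-7-[(1R)-1-hydroxy-4-methyl-3-oxopent-4-en-1-yl]-4,7-dimethyl-6-oxobicyclo[3.1.1]heptan-2-yl benzoate
Product: 12 (1R,2S,4R,5R,7R)-7-[(1R)-1-[(tert-butyldimethylsilyl)oxy]-4-methyl-3-oxopent-4-en-1-yl]-4,7-dimethyl-6-oxobicyclo[3.1.1]heptan-2-yl benzoate
Conditions: t-BuMe2SiOSO2CF3, 2,6-lutidine, CH2Cl2, −78 °C
Reagents that add atoms: tert-butyldimethylsilyl trifluoromethanesulfonate, CC(C)(C)[Si](C)(C)OS(=O)(=O)C(F)(F)F
Why: Silylation under non-basic conditions blocks retro-aldol cleavage and oxa-Michael addition of the C3 hydroxyl to the enone, and keeps this oxygen out of the acylation in step 9.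

Step 8
Reactants: 12 (1R,2S,4R,5R,7R)-7-[(1R)-1-[(tert-butyldimethylsilyl)oxy]-4-methyl-3-oxopent-4-en-1-yl]-4,7-dimethyl-6-oxobicyclo[3.1.1]heptan-2-yl benzoate
Product: 14 (1R,2R,3R,7R,8R,9R,11S)-3-[(tert-butyldimethylsilyl)oxy]-7-hydroxy-2,6,6,9-tetramethyl-5-oxotricyclo[5.4.0.0^2,8]undecan-11-yl benzoate, via copper enolate 13 (not isolated)
Conditions: [(Ph3P)CuH]6 (0.4 equiv), toluene, −40 → 0 °C; then aq. NH4Cl
Reagents that add atoms: none
Why: Copper hydride reductive aldol cyclisation: conjugate hydride delivery to the unsubstituted β-carbon gives the C11 enolate 13 regiospecifically (no stereocentre arises, C11 becomes CMe2), and it adds to the strained, non-enolisable cyclobutanone to close the seven-membered ring. The tether from C4 can reach only the face of C6 anti to the three-carbon bridge, which fixes C6 with the hydroxyl on the bridge side.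

Step 9
Reactants: 14 (1R,2R,3R,7R,8R,9R,11S)-3-[(tert-butyldimethylsilyl)oxy]-7-hydroxy-2,6,6,9-tetramethyl-5-oxotricyclo[5.4.0.0^2,8]undecan-11-yl benzoate
Product: 15 methyl (1R,2R,3R,7R,8R,9R,11S)-11-(benzoyloxy)-3-[(tert-butyldimethylsilyl)oxy]-2,6,6,9-tetramethyl-5-oxotricyclo[5.4.0.0^2,8]undecan-7-yl oxalate
Conditions: ClC(O)CO2Me, 4-(dimethylamino)pyridine, pyridine, CH2Cl2, 0 °C → rt
Reagents that add atoms: methyl chlorooxoacetate, COC(=O)C(=O)Cl
Why: Acylation of the tertiary alcohol with a small, very electrophilic acid chloride under conditions that generate no alkoxide (no retro-aldol); the ester cannot eliminate because its β-carbons are two bridgeheads and a quaternary carbon.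

Step 10
Reactants: 15 methyl (1R,2R,3R,7R,8R,9R,11S)-11-(benzoyloxy)-3-[(tert-butyldimethylsilyl)oxy]-2,6,6,9-tetramethyl-5-oxotricyclo[5.4.0.0^2,8]undecan-7-yl oxalate
Product: 16 (1R,2R,3R,7S,8S,9R,11S)-3-[(tert-butyldimethylsilyl)oxy]-2,6,6,9-tetramethyl-5-oxotricyclo[5.4.0.0^2,8]undecan-11-yl benzoate
Conditions: Bu3SnH, 2,2'-azobis(2-methylpropionitrile), PhSeSePh (10 mol %), toluene, 100 °C
Reagents that add atoms: none
Why: Radical deoxygenation of a tert-alkyl methyl oxalate (Barton–McCombie-type stannane chain); the C6 radical is held pyramidal by the rings, so hydrogen can only enter where the oxygen left. PhSeH formed in the flask should trap the radical faster than it can undergo 1,2-acyl shift or cyclobutane opening.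

Step 11
Reactants: 16 (1R,2R,3R,7S,8S,9R,11S)-3-[(tert-butyldimethylsilyl)oxy]-2,6,6,9-tetramethyl-5-oxotricyclo[5.4.0.0^2,8]undecan-11-yl benzoate
Product: 17 (1R,2R,3R,7S,8S,9R,11S)-3-[(tert-butyldimethylsilyl)oxy]-11-hydroxy-2,6,6,9-tetramethyltricyclo[5.4.0.0^2,8]undecan-5-one
Conditions: K2CO3, MeOH, 0 °C → rt
Reagents that add atoms: none
Why: Base-catalysed transesterification removes the benzoate; the silyl ether is stable to carbonate and silyloxide is a poor leaving group, so the β-silyloxy ketone should survive. C6 no longer bears oxygen, so C8 can now be taken to the ketone without risk of fragmentation.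

Step 12
Reactants: 17 (1R,2R,3R,7S,8S,9R,11S)-3-[(tert-butyldimethylsilyl)oxy]-11-hydroxy-2,6,6,9-tetramethyltricyclo[5.4.0.0^2,8]undecan-5-one
Product: 18 (1R,2R,3R,7S,8S,9R)-3-[(tert-butyldimethylsilyl)oxy]-2,6,6,9-tetramethyltricyclo[5.4.0.0^2,8]undecane-5,11-dione
Conditions: Dess–Martin periodinane, NaHCO3, CH2Cl2, rt
Reagents that add atoms: none
Why: Dess–Martin oxidation under buffered, neutral conditions; C7 is a bridgehead and cannot enolise, and C10 is not α to the new ketone, so no stereocentre is at risk.

Step 13
Reactants: 18 (1R,2R,3R,7S,8S,9R)-3-[(tert-butyldimethylsilyl)oxy]-2,6,6,9-tetramethyltricyclo[5.4.0.0^2,8]undecane-5,11-dione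
Product: 19 (1R,2R,3R,7S,8S,9R)-3-hydroxy-2,6,6,9-tetramethyltricyclo[5.4.0.0^2,8]undecane-5,11-dione
Conditions: HF·pyridine, THF, 0 °C → rt
Reagents that add atoms: none
Why: Desilylation with an acidic fluoride source; the medium is never basic, so the β-hydroxy ketone should not undergo retro-aldol ring opening or dehydration.

Step 14
Reactants: 19 (1R,2R,3R,7S,8S,9R)-3-hydroxy-2,6,6,9-tetramethyltricyclo[5.4.0.0^2,8]undecane-5,11-dione
Product: 20 (1R,2R,3R,5R,7S,8S,9R)-3,5-dihydroxy-2,6,6,9-tetramethyltricyclo[5.4.0.0^2,8]undecan-11-one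
Conditions: Me4NBH(OAc)3, MeCN/AcOH, −30 °C
Reagents that add atoms: none
Why: Evans–Saksena hydroxyl-directed reduction: the reagent exchanges an acetate for the C3 hydroxyl and delivers hydride to C1 from the face of the C3–O bond, which should give the trans (anti) diol. Triacetoxyborohydride reduces only ketones with a neighbouring hydroxyl, so the C8 ketone stays.

Step 15
Reactants: 20 (1R,2R,3R,5R,7S,8S,9R)-3,5-dihydroxy-2,6,6,9-tetramethyltricyclo[5.4.0.0^2,8]undecan-11-one; 21 (2Z)-2-methylbut-2-enoic acid (angelic acid)
Product: 23 (1R,2R,3R,5R,7S,8S,9R)-2,6,6,9-tetramethyl-11-oxotricyclo[5.4.0.0^2,8]undecane-3,5-diyl bis[(2Z)-2-methylbut-2-enoate], via mixed anhydride 22 (not isolated)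
Conditions: 21 (4 equiv), 2,4,6-Cl3C6H2COCl (4 equiv), Et3N, toluene, rt; then 20, 80 °C
Reagents that add atoms: (2Z)-2-methylbut-2-enoic acid (second equivalent of 21, which acylates the second hydroxyl), C/C=C(/C)C(=O)O
Why: Yamaguchi-type double esterification: each of the two hydroxyls (C1 and C3) attacks the unhindered angeloyl carbonyl of one molecule of mixed anhydride 22, so two molecules of 21 are consumed per molecule of 20 and the anhydride is used in excess to drive the second acylation. No nucleophilic catalyst is used, since conjugate addition–elimination of such a catalyst is the usual path from angelate to tiglate, and the step is last so that nothing follows the labile esters.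

## Compound list

1 | (3R)-3,7-dimethyloct-6-enoic acid [(R)-citronellic acid] | OC(=O)C[C@H](C)CCC=C(C)C | starting material
2 | (3R)-3-methyl-6-oxohexanoic acid | OC(=O)C[C@H](C)CCC=O | intermediate
3 | (3R,5S)-5-(benzoyloxy)-3-methyl-6-oxohexanoic acid | OC(=O)C[C@H](C)C[C@H](OC(=O)c1ccccc1)C=O | intermediate
4 | (3R,5S,6E)-5-(benzoyloxy)-3,7-dimethyl-8-oxooct-6-enoic acid | OC(=O)C[C@H](C)C[C@H](OC(=O)c1ccccc1)/C=C(\C)C=O | intermediate
5 | (3R,5S,6E)-5-(benzoyloxy)-3,7-dimethylnona-6,8-dienoic acid | OC(=O)C[C@H](C)C[C@H](OC(=O)c1ccccc1)/C=C(\C)C=C | intermediate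
6 | (3R,5S,6E)-5-(benzoyloxy)-3,7-dimethylnona-6,8-dienoyl chloride | ClC(=O)C[C@H](C)C[C@H](OC(=O)c1ccccc1)/C=C(\C)C=C | intermediate
7 | (3R,5S,6E)-3,7-dimethyl-1-oxonona-1,6,8-trien-5-yl benzoate (ketene) | O=C=C[C@H](C)C[C@H](OC(=O)c1ccccc1)/C=C(\C)C=C | intermediate
8 | (1R,2S,4R,5R,7R)-7-ethenyl-4,7-dimethyl-6-oxobicyclo[3.1.1]heptan-2-yl benzoate | C=C[C@]2(C)[C@@H]3C(=O)[C@H]2[C@@H](OC(=O)c1ccccc1)C[C@H]3C | intermediate
9 | (1R,2S,4R,5R,7R)-7-formyl-4,7-dimethyl-6-oxobicyclo[3.1.1]heptan-2-yl benzoate | O=C[C@]2(C)[C@@H]3C(=O)[C@H]2[C@@H](OC(=O)c1ccccc1)C[C@H]3C | intermediate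
10 | 3-methylbut-3-en-2-one | CC(=O)C(C)=C | starting material
11 | (1R,2S,4R,5R,7R)-7-[(1R)-1-hydroxy-4-methyl-3-oxopent-4-en-1-yl]-4,7-dimethyl-6-oxobicyclo[3.1.1]heptan-2-yl benzoate | C=C(C)C(=O)C[C@@H](O)[C@]2(C)[C@@H]3C(=O)[C@H]2[C@@H](OC(=O)c1ccccc1)C[C@H]3C | intermediate
12 | (1R,2S,4R,5R,7R)-7-[(1R)-1-[(tert-butyldimethylsilyl)oxy]-4-methyl-3-oxopent-4-en-1-yl]-4,7-dimethyl-6-oxobicyclo[3.1.1]heptan-2-yl benzoate | C=C(C)C(=O)C[C@@H](O[Si](C)(C)C(C)(C)C)[C@]2(C)[C@@H]3C(=O)[C@H]2[C@@H](OC(=O)c1ccccc1)C[C@H]3C | intermediate
13 | monovalent copper enolate formed from 12 by conjugate hydride addition (C1–O–Cu, C1=C11; phosphine ligands omitted) | CC(C)=C(O[Cu])C[C@@H](O[Si](C)(C)C(C)(C)C)[C@]2(C)[C@@H]3C(=O)[C@H]2[C@@H](OC(=O)c1ccccc1)C[C@H]3C | intermediate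
14 | (1R,2R,3R,7R,8R,9R,11S)-3-[(tert-butyldimethylsilyl)oxy]-7-hydroxy-2,6,6,9-tetramethyl-5-oxotricyclo[5.4.0.0^2,8]undecan-11-yl benzoate | O=C1C[C@@H](O[Si](C)(C)C(C)(C)C)[C@]2(C)[C@@H]3[C@@](O)([C@H]2[C@@H](OC(=O)c4ccccc4)C[C@H]3C)C1(C)C | intermediate
15 | methyl (1R,2R,3R,7R,8R,9R,11S)-11-(benzoyloxy)-3-[(tert-butyldimethylsilyl)oxy]-2,6,6,9-tetramethyl-5-oxotricyclo[5.4.0.0^2,8]undecan-7-yl oxalate | O=C1C[C@@H](O[Si](C)(C)C(C)(C)C)[C@]2(C)[C@@H]3[C@@](OC(=O)C(=O)OC)([C@H]2[C@@H](OC(=O)c4ccccc4)C[C@H]3C)C1(C)C | intermediate
16 | (1R,2R,3R,7S,8S,9R,11S)-3-[(tert-butyldimethylsilyl)oxy]-2,6,6,9-tetramethyl-5-oxotricyclo[5.4.0.0^2,8]undecan-11-yl benzoate | O=C1C[C@@H](O[Si](C)(C)C(C)(C)C)[C@]2(C)[C@@H]3[C@@H]([C@H]2[C@@H](OC(=O)c4ccccc4)C[C@H]3C)C1(C)C | intermediate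
17 | (1R,2R,3R,7S,8S,9R,11S)-3-[(tert-butyldimethylsilyl)oxy]-11-hydroxy-2,6,6,9-tetramethyltricyclo[5.4.0.0^2,8]undecan-5-one | O=C1C[C@@H](O[Si](C)(C)C(C)(C)C)[C@]2(C)[C@@H]3[C@@H]([C@H]2[C@@H](O)C[C@H]3C)C1(C)C | intermediate
18 | (1R,2R,3R,7S,8S,9R)-3-[(tert-butyldimethylsilyl)oxy]-2,6,6,9-tetramethyltricyclo[5.4.0.0^2,8]undecane-5,11-dione | O=C1C[C@@H](O[Si](C)(C)C(C)(C)C)[C@]2(C)[C@@H]3[C@@H]([C@H]2C(=O)C[C@H]3C)C1(C)C | intermediate
19 | (1R,2R,3R,7S,8S,9R)-3-hydroxy-2,6,6,9-tetramethyltricyclo[5.4.0.0^2,8]undecane-5,11-dione | O=C1C[C@@H](O)[C@]2(C)[C@@H]3[C@@H]([C@H]2C(=O)C[C@H]3C)C1(C)C | intermediate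
20 | (1R,2R,3R,5R,7S,8S,9R)-3,5-dihydroxy-2,6,6,9-tetramethyltricyclo[5.4.0.0^2,8]undecan-11-one | O[C@@H]1C[C@@H](O)[C@]2(C)[C@@H]3[C@@H]([C@H]2C(=O)C[C@H]3C)C1(C)C | intermediate
21 | (2Z)-2-methylbut-2-enoic acid (angelic acid) | C/C=C(/C)C(=O)O | starting material
22 | (2Z)-2-methylbut-2-enoic 2,4,6-trichlorobenzoic anhydride | C/C=C(/C)C(=O)OC(=O)c1c(Cl)cc(Cl)cc1Cl | intermediate
23 | (1R,2R,3R,5R,7S,8S,9R)-2,6,6,9-tetramethyl-11-oxotricyclo[5.4.0.0^2,8]undecane-3,5-diyl bis[(2Z)-2-methylbut-2-enoate] (CNP0283599.1) | C/C=C(/C)C(=O)O[C@@H]1C[C@@H](OC(=O)/C(C)=C\C)[C@]2(C)[C@@H]3[C@@H]([C@H]2C(=O)C[C@H]3C)C1(C)C | target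

## Step count and least certain steps

Total step count: 15. Longest linear sequence: 15 steps (from 1; 10 and 21 are bought).

**Step 4 (key step).** The most likely failure is dimerisation or oligomerisation of the unstabilised aldoketene before it finds the tethered diene. Next is incomplete selection of the alkene face if the benzoate-bearing centre controls the approach less well than argued. The fallback sets out from 5, through its acid chloride 6 and Me2NH, and gives the N,N-dimethylamide F1. Activation with (CF3SO2)2O and 2,4,6-collidine in 1,2-dichloroethane at 80 °C gives the keteniminium triflate F2, which cannot dimerise, is far more electrophilic and follows the same regiochemical preference. It cyclises to the cyclobutaniminium triflate F3, and hydrolysis with aqueous NaHCO3 returns to the route at 8.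

**Step 8.** The likely failure is conjugate reduction without ring closure, because bond formation between the fully substituted C11 and the congested C6 is slow or reversible. Direct hydride attack on the cyclobutanone is the second risk. The fallback sets out from 12 and separates the two events: 1,4-hydrosilylation with Et3SiH and RhCl(PPh3)3 gives the triethylsilyl enol ether F4, and an intramolecular Mukaiyama aldol addition with TiCl4 in CH2Cl2 at −78 °C returns to the route at 14.

**Step 10.** The likely failures are a 1,2-acyl shift of the C6 radical (C1 migrating from C11 to C6, contracting the seven-membered ring) and slow C–O fragmentation because the strained pyramidal radical is poorly stabilised. The fallback sets out from 14 and removes the migrating ketone first. NaBH4 reduces C1 to give the diol F5 (C1 epimers, of no consequence), and excess ClC(O)CO2Me with pyridine gives the bis-oxalate F6. Bu3SnH with the azo initiator cleaves only the tertiary oxalate to give the mono-oxalate F7, and K2CO3 in MeOH removes the remaining oxalate and the benzoate to give the diol F8. Dess–Martin oxidation of both hydroxyls returns to the route at 18.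

**Step 6.** The likely failures are insufficient facial discrimination or low conversion with the hindered α-quaternary aldehyde, and polymerisation of 10 or oxa-Michael cyclisation of the product. The fallback sets out from 9 and replaces steps 6 to 8. A proline-catalysed aldol addition of 3-methylbutan-2-one (L-proline, the ketone as co-solvent), a reaction class that works best with α-quaternary aldehydes, gives the hydroxy ketone F9, and silylation as in step 7 gives the silyl ether F10. Acid-mediated bromination at the more substituted α-carbon with PhNMe3Br3 gives the bromo ketone F11, and SmI2 in THF at −78 °C effects a Reformatsky-type ring closure that returns to the route at 14.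

**Step 15.** The likely failures are Z to E isomerisation of the angeloyl group during a slow acylation of two neopentyl-type alcohols, and incomplete second acylation. The fallback sets out from 20 and builds the Z-alkenes on the molecule. Esterification of both hydroxyls with two equivalents of 2-[bis(2,2,2-trifluoroethoxy)phosphoryl]propanoic acid (dicyclohexylcarbodiimide, 4-(dimethylamino)pyridine) gives the bis-phosphonate F12. A twofold Still–Gennari olefination with acetaldehyde (KN(SiMe3)2, 18-crown-6, THF, −78 °C), in which the phosphonate is far more acidic than the C8 ketone, returns to the route at 23.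

## Further compounds

F1 | step 4 | (3R,5S,6E)-1-(dimethylamino)-3,7-dimethyl-1-oxonona-6,8-dien-5-yl benzoate | CN(C)C(=O)C[C@H](C)C[C@H](OC(=O)c1ccccc1)/C=C(\C)C=C
F2 | step 4 | keteniminium triflate derived from F1 | C[N+](C)=C=C[C@H](C)C[C@H](OC(=O)c1ccccc1)/C=C(\C)C=C.[O-]S(=O)(=O)C(F)(F)F
F3 | step 4 | N,N-dimethyl cyclobutaniminium triflate corresponding to 8 | C=C[C@]2(C)[C@@H]3C(=[N+](C)C)[C@H]2[C@@H](OC(=O)c1ccccc1)C[C@H]3C.[O-]S(=O)(=O)C(F)(F)F
F4 | step 8 | triethylsilyl enol ether of the saturated ketone derived from 12 (C1–OSiEt3, C1=C11) | CC(C)=C(O[Si](CC)(CC)CC)C[C@@H](O[Si](C)(C)C(C)(C)C)[C@]2(C)[C@@H]3C(=O)[C@H]2[C@@H](OC(=O)c1ccccc1)C[C@H]3C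
F5 | step 10 | C1,C6-diol obtained from 14 by reduction of the C1 ketone (C1 epimers) | OC1C[C@@H](O[Si](C)(C)C(C)(C)C)[C@]2(C)[C@@H]3[C@@](O)([C@H]2[C@@H](OC(=O)c4ccccc4)C[C@H]3C)C1(C)C
F6 | step 10 | bis(methyl oxalate) of F5 | COC(=O)C(=O)OC1C[C@@H](O[Si](C)(C)C(C)(C)C)[C@]2(C)[C@@H]3[C@@](OC(=O)C(=O)OC)([C@H]2[C@@H](OC(=O)c4ccccc4)C[C@H]3C)C1(C)C
F7 | step 10 | C1 methyl oxalate with C6–H (C1 epimers) | COC(=O)C(=O)OC1C[C@@H](O[Si](C)(C)C(C)(C)C)[C@]2(C)[C@@H]3[C@@H]([C@H]2[C@@H](OC(=O)c4ccccc4)C[C@H]3C)C1(C)C
F8 | step 10 | C1,C8-diol with C3 silyl ether (C1 epimers) | OC1C[C@@H](O[Si](C)(C)C(C)(C)C)[C@]2(C)[C@@H]3[C@@H]([C@H]2[C@@H](O)C[C@H]3C)C1(C)C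
F9 | step 6 | (1R,2S,4R,5R,7R)-7-[(1R)-1-hydroxy-4-methyl-3-oxopentyl]-4,7-dimethyl-6-oxobicyclo[3.1.1]heptan-2-yl benzoate | CC(C)C(=O)C[C@@H](O)[C@]2(C)[C@@H]3C(=O)[C@H]2[C@@H](OC(=O)c1ccccc1)C[C@H]3C
F10 | step 6 | tert-butyldimethylsilyl ether of F9 | CC(C)C(=O)C[C@@H](O[Si](C)(C)C(C)(C)C)[C@]2(C)[C@@H]3C(=O)[C@H]2[C@@H](OC(=O)c1ccccc1)C[C@H]3C
F11 | step 6 | tertiary α-bromo ketone derived from F10 | CC(C)(Br)C(=O)C[C@@H](O[Si](C)(C)C(C)(C)C)[C@]2(C)[C@@H]3C(=O)[C@H]2[C@@H](OC(=O)c1ccccc1)C[C@H]3C
F12 | step 15 | bis{2-[bis(2,2,2-trifluoroethoxy)phosphoryl]propanoate} of 20 (phosphonate α-carbons unspecified) | CC(C(=O)O[C@@H]1C[C@@H](OC(=O)C(C)P(=O)(OCC(F)(F)F)OCC(F)(F)F)[C@]2(C)[C@@H]3[C@@H]([C@H]2C(=O)C[C@H]3C)C1(C)C)P(=O)(OCC(F)(F)F)OCC(F)(F)F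
A1 | alternative 1 | (2E,4R,6R,8E,10R)-4,6-dihydroxy-3,7,7,10-tetramethylcycloundeca-2,8-dien-1-one | O=C1/C=C(\C)[C@H](O)C[C@@H](O)C(C)(C)/C=C/[C@H](C)C1
A2 | alternative 2 | cis-fused bicyclo[5.4.0]undecan-3-one keto tosylate (C6–OTs, C8=O, bond C6–C7 absent; hydroxyls shown free) | O=C1C[C@@H](C)[C@H]2[C@H](OS(=O)(=O)c3ccc(C)cc3)C(C)(C)[C@H](O)C[C@@H](O)[C@@]2(C)C1
A3 | alternative 3 | 9-nor ketone (bicyclo[2.1.1]hexan-2-one bridged by the seven-membered ring) | O[C@@H]1C[C@@H](O)[C@]2(C)[C@@H]3[C@@H]([C@H]2C(=O)[C@H]3C)C1(C)C
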